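Everything rests on cutting ring C at the O1–C8a bond. Because O1 joins the sp3 carbon C2 to the aromatic carbon C8a of ring A, ring C can be closed by letting the C2 hydroxyl of an enantioenriched open-chain diol arylate a bromide at C8a under copper catalysis. The C2–O bond stays intact throughout, so the S configuration set earlier by a catalytic ketone reduction is carried through unchanged. The substrate is a (1S)-1-(ring B aryl)-3-(2-bromoaryl)propane-1,3-diol with MOM-protected phenols and a silylated side-chain carbinol, assembled by aldol union of a ring A bromoaldehyde and a ring B methyl ketone. C4 oxidation and acid unmasking complete the flavanone.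

Key step: step 12

Remark: the carbinol carbon that becomes C4 is formed without control in step 10 and is carried as both epimers (left undefined in the SMILES of 21–23) until step 13 removes it. MOM = methoxymethyl, TBS = tert-butyldimethylsilyl.

Step 1
Reactants: 1 5-bromoresorcinol
Product: 2 1-bromo-3,5-bis(methoxymethoxy)benzene
Conditions: MOMCl (2.5 equiv), iPr2NEt, CH2Cl2, 0 °C → rt
Reagents that add atoms: chloromethyl methyl ether, COCCl
Why: Base-mediated O-alkylation of both phenols (Williamson-type acetal formation) should be clean, and the MOM ethers later act as ortho-directing groups that last until the final unmasking.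

Step 2
Reactants: 2 1-bromo-3,5-bis(methoxymethoxy)benzene; 3 prenyl bromide (1-bromo-3-methylbut-2-ene)
Product: 6 5-bromo-1,3-bis(methoxymethoxy)-2-(3-methylbut-2-en-1-yl)benzene, via aryllithium 4 (not isolated), via arylcopper 5 (not isolated)
Conditions: LiN(iPr)2 (LDA, 1.1 equiv), THF, −78 °C; CuBr·SMe2 (1.1 equiv), −78 → −40 °C; prenyl bromide, → 0 °C
Reagents that add atoms: none
Why: Directed ortho-metalation with an amide base (which, unlike an alkyllithium, does not exchange the bromine) should remove the proton flanked and chelated by both MOM ethers, and the derived arylcopper should substitute prenyl bromide at its primary carbon (copper-mediated allylic alkylation), placing the prenyl group between the two oxygens.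

Step 3
Reactants: 6 5-bromo-1,3-bis(methoxymethoxy)-2-(3-methylbut-2-en-1-yl)benzene
Product: 7 (2S)-2-{[4-bromo-2,6-bis(methoxymethoxy)phenyl]methyl}-3,3-dimethyloxirane
Conditions: L-fructose-derived Shi ketone 1,2:4,5-di-O-isopropylidene-β-L-erythro-2,3-hexodiulo-2,6-pyranose (30 mol %), Oxone (2KHSO5·KHSO4·K2SO4), K2CO3, n-Bu4NHSO4, MeCN–CH2(OMe)2 / aq. Na2B4O7–Na2H2EDTA buffer, 0 °C
Reagents that add atoms: Oxone (active oxidant potassium peroxymonosulfate, KHSO5), [K+].[O-]S(=O)(=O)OO
Why: Shi asymmetric epoxidation, in which the dioxirane formed from the L-configured ketone should transfer oxygen to the trisubstituted alkene through a spiro transition state on the face that gives the S epoxide carbon (the D-fructose-derived ketone gives R); the step is placed before any aldehyde is present because Oxone would oxidise one.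

Step 4
Reactants: 7 (2S)-2-{[4-bromo-2,6-bis(methoxymethoxy)phenyl]methyl}-3,3-dimethyloxirane
Product: 8 (2S)-1-[4-bromo-2,6-bis(methoxymethoxy)phenyl]-3-methylbut-3-en-2-ol
Conditions: Et2Al(TMP) (3 equiv; made from 2,2,6,6-tetramethylpiperidine, n-BuLi and Et2AlCl), toluene, 0 °C; aq. KNaC4H4O6 work-up
Reagents that add atoms: none
Why: Aluminium amide-promoted rearrangement of a trisubstituted epoxide to an allylic alcohol (syn β-elimination within the aluminium-bound epoxide) should break the tertiary C–O bond and remove a methyl proton, giving the isopropenyl carbinol while the C–O bond at the stereocentre is untouched and its S configuration is kept.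

Step 5
Reactants: 8 (2S)-1-[4-bromo-2,6-bis(methoxymethoxy)phenyl]-3-methylbut-3-en-2-ol
Product: 9 {[(2S)-1-[4-bromo-2,6-bis(methoxymethoxy)phenyl]-3-methylbut-3-en-2-yl]oxy}(tert-butyl)dimethylsilane
Conditions: TBSCl, imidazole, DMF, rt
Reagents that add atoms: tert-butyldimethylsilyl chloride, CC(C)(C)[Si](C)(C)Cl
Why: Standard silylation of a secondary alcohol masks the allylic hydroxyl so that it is neither oxidised in step 13 nor available as a competing nucleophile.

Step 6
Reactants: 9 {[(2S)-1-[4-bromo-2,6-bis(methoxymethoxy)phenyl]-3-methylbut-3-en-2-yl]oxy}(tert-butyl)dimethylsilane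
Product: 11 6-bromo-3-[(2S)-2-{[tert-butyl(dimethyl)silyl]oxy}-3-methylbut-3-en-1-yl]-2,4-bis(methoxymethoxy)benzaldehyde, via aryllithium 10 (not isolated)
Conditions: LiN(iPr)2 (1.2 equiv), THF, −78 °C, 1 h; DMF, −78 °C; H2O
Reagents that add atoms: N,N-dimethylformamide, CN(C)C=O
Why: Directed ortho-metalation at the only ring protons left (two equivalent positions, each acidified by a flanking MOM ether and the bromine) followed by formylation with DMF should give the aldehyde; the ortho-bromo aryllithium is held at −78 °C to prevent aryne formation, and the formyl group is installed only now because it would not survive steps 3 and 4.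

Step 7
Reactants: 12 4-bromocatechol
Product: 13 4-bromo-1,2-bis(methoxymethoxy)benzene
Conditions: MOMCl (2.5 equiv), iPr2NEt, CH2Cl2, 0 °C → rt
Reagents that add atoms: chloromethyl methyl ether, COCCl
Why: The same O-alkylation as in step 1 protects the catechol and provides the directing group for the next metalation.

Step 8
Reactants: 13 4-bromo-1,2-bis(methoxymethoxy)benzene; 14 geranyl bromide
Product: 17 1-bromo-2-[(2E)-3,7-dimethylocta-2,6-dien-1-yl]-3,4-bis(methoxymethoxy)benzene, via aryllithium 15 (not isolated), via arylcopper 16 (not isolated)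
Conditions: LiN(iPr)2 (1.1 equiv), THF, −78 °C; CuBr·SMe2 (1.1 equiv), −78 °C; geranyl bromide, −78 → 0 °C
Reagents that add atoms: none
Why: Amide-base directed ortho-metalation should occur at C3, the position between the MOM ether and the bromine; transmetalation to copper at −78 °C stops loss of LiBr, and the arylcopper should alkylate geranyl bromide at its primary carbon with the E alkene intact.

Step 9
Reactants: 17 1-bromo-2-[(2E)-3,7-dimethylocta-2,6-dien-1-yl]-3,4-bis(methoxymethoxy)benzene
Product: 19 1-{2-[(2E)-3,7-dimethylocta-2,6-dien-1-yl]-3,4-bis(methoxymethoxy)phenyl}ethan-1-one, via aryllithium 18 (not isolated)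
Conditions: n-BuLi (1.05 equiv), THF, −78 °C; MeC(O)N(OMe)Me, −78 → 0 °C; H2O
Reagents that add atoms: N-methoxy-N-methylacetamide, CC(=O)N(C)OC
Why: Fast bromine–lithium exchange at −78 °C followed by acylation with the Weinreb amide (Weinreb ketone synthesis), whose chelated tetrahedral adduct prevents over-addition, should give the methyl ketone.

Step 10
Reactants: 19 1-{2-[(2E)-3,7-dimethylocta-2,6-dien-1-yl]-3,4-bis(methoxymethoxy)phenyl}ethan-1-one; 11 6-bromo-3-[(2S)-2-{[tert-butyl(dimethyl)silyl]oxy}-3-methylbut-3-en-1-yl]-2,4-bis(methoxymethoxy)benzaldehyde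
Product: 21 3-{6-bromo-3-[(2S)-2-{[tert-butyl(dimethyl)silyl]oxy}-3-methylbut-3-en-1-yl]-2,4-bis(methoxymethoxy)phenyl}-1-{2-[(2E)-3,7-dimethylocta-2,6-dien-1-yl]-3,4-bis(methoxymethoxy)phenyl}-3-hydroxypropan-1-one (both C3 epimers), via lithium enolate 20 (not isolated)
Conditions: LiN(iPr)2 (1.05 equiv), THF, −78 °C; then 11, −78 °C; AcOH quench at −78 °C
Reagents that add atoms: none
Why: Directed (crossed) aldol addition of the preformed lithium enolate to the non-enolisable aldehyde should give the β-hydroxy ketone, the cold acidic quench guarding against retro-aldol cleavage and dehydration; the new carbinol (future C4) needs no control because step 13 oxidises it.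

Step 11
Reactants: 21 the β-hydroxy ketone of step 10 (both C3 epimers)
Product: 22 (1S)-3-{6-bromo-3-[(2S)-2-{[tert-butyl(dimethyl)silyl]oxy}-3-methylbut-3-en-1-yl]-2,4-bis(methoxymethoxy)phenyl}-1-{2-[(2E)-3,7-dimethylocta-2,6-dien-1-yl]-3,4-bis(methoxymethoxy)phenyl}propane-1,3-diol (both C3 epimers)
Conditions: RuCl[(S,S)-TsDPEN](p-cymene) (3 mol %), HCO2H–Et3N (1:1), CH2Cl2, 30 °C
Reagents that add atoms: none
Why: Noyori-type asymmetric transfer hydrogenation of an aryl ketone, in which the (S,S)-configured ruthenium hydride should add to the face that gives the (1S) benzylic alcohol (ring B as the recognised aryl group, as acetophenone gives the S alcohol) under catalyst control for both C3 epimers; it is preferred to borane reagents because it tolerates the free hydroxyl and leaves the isopropenyl and geranyl alkenes untouched.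

Step 12
Reactants: 22 the (1S)-bromo diol of step 11 (both C3 epimers)
Product: 23 (2S)-6-[(2S)-2-{[tert-butyl(dimethyl)silyl]oxy}-3-methylbut-3-en-1-yl]-2-{2-[(2E)-3,7-dimethylocta-2,6-dien-1-yl]-3,4-bis(methoxymethoxy)phenyl}-5,7-bis(methoxymethoxy)-3,4-dihydro-2H-chromen-4-ol (both C4 epimers)
Conditions: CuI (10 mol %), 3,4,7,8-tetramethyl-1,10-phenanthroline (20 mol %), Cs2CO3 (2 equiv), degassed toluene (0.05 M), 110 °C, Ar
Reagents that add atoms: none
Why: In this Ullmann-type C–O coupling, Cs2CO3 and the phenanthroline-ligated monovalent copper should turn the C2 hydroxyl into a copper alkoxide, which activates the C8a–Br bond and releases the aryl ether by C–O bond-forming reductive elimination. The closest known reactions are the CuI/phenanthroline/Cs2CO3 etherifications of aryl bromides with secondary alcohols and their intramolecular use for chromans and flavans. Ring C closes in a 6-exo mode, O1 reaching C8a across the C2–C3–C4–C4a tether while bromide leaves outside the ring. No stereocentre is created: C2 keeps its S configuration because only its O–H bond reacts, and C4 remains an epimer mixture that step 13 removes. The selectivity needed is between the two hydroxyls, and ring size secures it, since the C4 hydroxyl could only close a four-membered ring; the side-chain oxygen is silylated, and the MOM ethers, both meta to C8a, do not deactivate the bromide.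

Step 13
Reactants: 23 the protected (2S)-flavan-4-ol of step 12 (both C4 epimers)
Product: 24 (2S)-6-[(2S)-2-{[tert-butyl(dimethyl)silyl]oxy}-3-methylbut-3-en-1-yl]-2-{2-[(2E)-3,7-dimethylocta-2,6-dien-1-yl]-3,4-bis(methoxymethoxy)phenyl}-5,7-bis(methoxymethoxy)-2,3-dihydro-4H-chromen-4-one
Conditions: Dess–Martin periodinane (1.5 equiv), NaHCO3, CH2Cl2, 0 °C → rt
Reagents that add atoms: none
Why: Dess–Martin oxidation of the secondary benzylic alcohol under buffered, non-acidic conditions should give the flavanone from both C4 epimers without touching the alkenes, the acetals or the silyl ether and without opening ring C.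

Step 14
Reactants: 24 the protected (2S)-flavanone of step 13
Product: 25 (2S)-2-{2-[(2E)-3,7-dimethylocta-2,6-dien-1-yl]-3,4-dihydroxyphenyl}-5,7-dihydroxy-6-[(2S)-2-hydroxy-3-methylbut-3-en-1-yl]-2,3-dihydro-4H-chromen-4-one (CNP0120394.3)
Conditions: HCl (1.25 M in MeOH), 0 °C → rt
Reagents that add atoms: none
Why: Acid-catalysed acetal exchange with methanol should remove the four aryl MOM ethers and methanolyse the silyl ether in one operation, the low temperature being chosen to spare the geranyl and isopropenyl alkenes, the allylic alcohol and the C2 centre.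

Compound list

1 | 5-bromoresorcinol | Oc1cc(O)cc(Br)c1 | starting material
2 | 1-bromo-3,5-bis(methoxymethoxy)benzene | COCOc1cc(Br)cc(OCOC)c1 | intermediate
3 | prenyl bromide (1-bromo-3-methylbut-2-ene) | CC(C)=CCBr | starting material
4 | [4-bromo-2,6-bis(methoxymethoxy)phenyl]lithium (not isolated) | [Li]c1c(OCOC)cc(Br)cc1OCOC | intermediate
5 | [4-bromo-2,6-bis(methoxymethoxy)phenyl]copper (not isolated) | [Cu]c1c(OCOC)cc(Br)cc1OCOC | intermediate
6 | 5-bromo-1,3-bis(methoxymethoxy)-2-(3-methylbut-2-en-1-yl)benzene | CC(C)=CCc1c(OCOC)cc(Br)cc1OCOC | intermediate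
7 | (2S)-2-{[4-bromo-2,6-bis(methoxymethoxy)phenyl]methyl}-3,3-dimethyloxirane | COCOc1cc(Br)cc(OCOC)c1C[C@@H]1OC1(C)C | intermediate
8 | (2S)-1-[4-bromo-2,6-bis(methoxymethoxy)phenyl]-3-methylbut-3-en-2-ol | C=C(C)[C@@H](O)Cc1c(OCOC)cc(Br)cc1OCOC | intermediate
9 | TBS ether of 8, (S) | C=C(C)[C@@H](O[Si](C)(C)C(C)(C)C)Cc1c(OCOC)cc(Br)cc1OCOC | intermediate
10 | {6-bromo-3-[(2S)-2-(TBS-oxy)-3-methylbut-3-en-1-yl]-2,4-bis(methoxymethoxy)phenyl}lithium (not isolated) | C=C(C)[C@@H](O[Si](C)(C)C(C)(C)C)Cc1c(OCOC)cc(Br)c([Li])c1OCOC | intermediate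
11 | 6-bromo-3-[(2S)-2-(TBS-oxy)-3-methylbut-3-en-1-yl]-2,4-bis(methoxymethoxy)benzaldehyde | C=C(C)[C@@H](O[Si](C)(C)C(C)(C)C)Cc1c(OCOC)cc(Br)c(C=O)c1OCOC | intermediate
12 | 4-bromocatechol | Oc1ccc(Br)cc1O | starting material
13 | 4-bromo-1,2-bis(methoxymethoxy)benzene | COCOc1ccc(Br)cc1OCOC | intermediate
14 | geranyl bromide | BrC/C=C(\C)CCC=C(C)C | starting material
15 | [6-bromo-2,3-bis(methoxymethoxy)phenyl]lithium (not isolated) | COCOc1ccc(Br)c([Li])c1OCOC | intermediate
16 | [6-bromo-2,3-bis(methoxymethoxy)phenyl]copper (not isolated) | COCOc1ccc(Br)c([Cu])c1OCOC | intermediate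
17 | 1-bromo-2-[(2E)-3,7-dimethylocta-2,6-dien-1-yl]-3,4-bis(methoxymethoxy)benzene | COCOc1ccc(Br)c(C/C=C(\C)CCC=C(C)C)c1OCOC | intermediate
18 | {2-[(2E)-3,7-dimethylocta-2,6-dien-1-yl]-3,4-bis(methoxymethoxy)phenyl}lithium (not isolated) | COCOc1ccc([Li])c(C/C=C(\C)CCC=C(C)C)c1OCOC | intermediate
19 | 1-{2-[(2E)-3,7-dimethylocta-2,6-dien-1-yl]-3,4-bis(methoxymethoxy)phenyl}ethan-1-one | CC(=O)c1ccc(OCOC)c(OCOC)c1C/C=C(\C)CCC=C(C)C | intermediate
20 | lithium enolate of 19 (not isolated) | [Li]OC(=C)c1ccc(OCOC)c(OCOC)c1C/C=C(\C)CCC=C(C)C | intermediate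
21 | aldol adduct, 3-(ring A aryl)-3-hydroxy-1-(ring B aryl)propan-1-one, both C3 epimers | C=C(C)[C@@H](O[Si](C)(C)C(C)(C)C)Cc1c(OCOC)cc(Br)c(C(O)CC(=O)c2ccc(OCOC)c(OCOC)c2C/C=C(\C)CCC=C(C)C)c1OCOC | intermediate
22 | (1S)-1-(ring B aryl)-3-(2-bromoaryl)propane-1,3-diol, both C3 epimers | C=C(C)[C@@H](O[Si](C)(C)C(C)(C)C)Cc1c(OCOC)cc(Br)c(C(O)C[C@@H](c2ccc(OCOC)c(OCOC)c2C/C=C(\C)CCC=C(C)C)O)c1OCOC | intermediate
23 | protected (2S)-flavan-4-ol, both C4 epimers | C=C(C)[C@@H](O[Si](C)(C)C(C)(C)C)Cc1c(OCOC)cc2c(c1OCOC)C(O)C[C@@H](c1ccc(OCOC)c(OCOC)c1C/C=C(\C)CCC=C(C)C)O2 | intermediate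
24 | protected (2S)-flavanone | C=C(C)[C@@H](O[Si](C)(C)C(C)(C)C)Cc1c(OCOC)cc2c(c1OCOC)C(=O)C[C@@H](c1ccc(OCOC)c(OCOC)c1C/C=C(\C)CCC=C(C)C)O2 | intermediate
25 | CNP0120394.3, (2S)-flavanone with (S)-2-hydroxy-3-methylbut-3-enyl at C6 | C=C(C)[C@@H](O)Cc1c(O)cc2c(c1O)C(=O)C[C@@H](c1ccc(O)c(O)c1C/C=C(\C)CCC=C(C)C)O2 | target

Total step count: 14. Longest linear sequence: 11 steps (steps 1–6, then 10–14, from 5-bromoresorcinol); the ring B branch is steps 7–9.

Steps most likely to fail

Step 12. Copper may fail to turn over, because the neighbouring C4 alkoxide or the diol as a chelate ties it up, or the hindered bromide may be reduced instead of etherified. The fallback sets out from 22 and returns to 23 by an elimination–addition that needs no metal catalyst. Lithium 2,2,6,6-tetramethylpiperidide (4 equiv, THF, −78 → 0 °C) should remove both hydroxyl protons and then H8, the same MOM/bromine-flanked position metalated in step 6. Loss of LiBr on warming gives the ring A 8,8a-aryne dilithium dialkoxide F1. Its C2 alkoxide should add at C8a, the aryne carbon distal to the C7 MOM ether, closing the six-membered ring. Protonation at C8 on work-up gives 23 with C2 untouched.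

Step 14. Protic acid may cause cyclisation of the freed phenols onto the geranyl or isopropenyl alkenes, solvolysis of the allylic alcohol, or ring opening with loss of configuration at C2. The fallback runs from 24 to 25 without protic acid. TMSOTf with 2,2′-bipyridyl (CH2Cl2, 0 °C) should exchange the four aryl MOM ethers for trimethylsilyl ethers, giving the tetrakis(trimethylsilyl) ether F4. Aqueous work-up hydrolyses this to the tetraphenol TBS ether F5. HF·pyridine buffered with pyridine (THF, 0 °C) then removes the remaining silyl group to give 25.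

Step 11. Hydride transfer to the hindered, electron-rich ketone may be slow, leaving time for dehydration of the aldol to the chalcone or retro-aldol cleavage, and catalyst control may be eroded. The fallback runs from 21 back to 22. The C4 hydroxyl is capped (TESCl, imidazole, DMF) to give the triethylsilyl ether F2, which can no longer dehydrate. Corey–Bakshi–Shibata reduction with (R)-2-methyl-CBS-oxazaborolidine and catecholborane (toluene, −78 °C; catecholborane spares the alkenes) should give the (1S)-alcohol triethylsilyl ether F3. HF·pyridine buffered with pyridine (THF, 0 °C) removes the triethylsilyl group while the TBS ether stays, returning 22.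

Further compounds

F1 | step 12 | ring A 8,8a-aryne dilithium dialkoxide derived from 22 | C=C(C)[C@@H](O[Si](C)(C)C(C)(C)C)CC1=C(OCOC)C#CC(C(O[Li])C[C@@H](c2ccc(OCOC)c(OCOC)c2C/C=C(\C)CCC=C(C)C)O[Li])=C1OCOC
F2 | step 11 | triethylsilyl ether of aldol adduct 21 | C=C(C)[C@@H](O[Si](C)(C)C(C)(C)C)Cc1c(OCOC)cc(Br)c(C(O[Si](CC)(CC)CC)CC(=O)c2ccc(OCOC)c(OCOC)c2C/C=C(\C)CCC=C(C)C)c1OCOC
F3 | step 11 | (1S)-alcohol triethylsilyl ether (C3 silyl ether of 22) | C=C(C)[C@@H](O[Si](C)(C)C(C)(C)C)Cc1c(OCOC)cc(Br)c(C(O[Si](CC)(CC)CC)C[C@@H](c2ccc(OCOC)c(OCOC)c2C/C=C(\C)CCC=C(C)C)O)c1OCOC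
F4 | step 14 | tetrakis(trimethylsilyl) ether of the flavanone, side-chain TBS ether retained | C=C(C)[C@@H](O[Si](C)(C)C(C)(C)C)Cc1c(O[Si](C)(C)C)cc2c(c1O[Si](C)(C)C)C(=O)C[C@@H](c1ccc(O[Si](C)(C)C)c(O[Si](C)(C)C)c1C/C=C(\C)CCC=C(C)C)O2
F5 | step 14 | tetraphenol TBS ether of the target | C=C(C)[C@@H](O[Si](C)(C)C(C)(C)C)Cc1c(O)cc2c(c1O)C(=O)C[C@@H](c1ccc(O)c(O)c1C/C=C(\C)CCC=C(C)C)O2
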